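**Retrosynthetic overview**
- Hopeafuran ⇐ its tetra-O-methyl ether (free 4-hydroxyphenyl on the stereocentre) by global O-demethylation.
- Seven-membered ketone ring (formed last) ⇐ C(=O)–CH(Ar) bond: carbene-bound acyl anion of a benzofuran-4-carbaldehyde adds 1,6 to a para-quinone methide made in the flask; this closes the ring and sets (S).
- Quinone methide ⇐ aryl silyl ether/benzhydryl acetate ⇐ carbinol ⇐ Suzuki biaryl bond between a 3-iodobenzofuran and a 3-aryl benzoxaborole.
- Benzofuran ring (formed first) ⇐ iodocyclisation of an ortho-alkynylanisole ⇐ Sonogashira coupling.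
- Benzoxaborole ⇐ aryllithium addition to 2-bromo-4,6-dimethoxybenzaldehyde, Br/Li exchange, borylation.

Assumption: 1, 5 and 6 are bought as catalogue compounds; the stereocentre of the target is (S) as read from the SMILES; the sense of induction of the triazolium salt in step 6 is a model prediction, and the mirror-image salt is equally available.

**Step 1**
Reactants: 1 2-bromo-3,5-dimethoxybenzaldehyde; 2 1-ethynyl-4-methoxybenzene
Product: 3 3,5-dimethoxy-2-[(4-methoxyphenyl)ethynyl]benzaldehyde
Conditions: PdCl2(PPh3)2 (3 mol%), CuI (3 mol%), Et3N, DMF, 70 °C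
Reagents that add atoms: none
Why: Sonogashira coupling, in which the ortho-formyl group activates the hindered C–Br bond towards oxidative addition to zerovalent palladium and the copper acetylide of 2 transmetalates, leaving the aldehyde and both methoxy groups untouched.

**Step 2**
Reactants: 3 3,5-dimethoxy-2-[(4-methoxyphenyl)ethynyl]benzaldehyde
Product: 4 3-iodo-6-methoxy-2-(4-methoxyphenyl)-1-benzofuran-4-carbaldehyde
Conditions: I2 (2 equiv), CH2Cl2, rt; aq Na2S2O3 work-up
Reagents that add atoms: iodine, I-I
Why: Electrophilic iodocyclisation of an ortho-alkynylanisole, in which the iodonium-activated alkyne is attacked 5-endo-dig by the adjacent methoxy oxygen at the anisyl-stabilised carbon and iodide then removes the O-methyl group irreversibly as MeI, whereas attack by the formyl oxygen is reversible and has no exit because no external nucleophile is present.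

**Step 3**
Reactants: 5 (4-bromophenoxy)tri(propan-2-yl)silane; 6 2-bromo-4,6-dimethoxybenzaldehyde
Product: 10 1-hydroxy-4,6-dimethoxy-3-{4-[tri(propan-2-yl)silyloxy]phenyl}-1,3-dihydro-2,1-benzoxaborole (racemic), via aryllithium 7 (not isolated), via lithium alkoxide 8 (not isolated), via dilithio alkoxide 9 (not isolated)
Conditions: 5, n-BuLi (1.05 equiv), THF, −78 °C; add 6, −78 °C; n-BuLi (1.2 equiv), −78 °C; B(OiPr)3, −78 °C → rt; aq NH4Cl
Reagents that add atoms: triisopropyl borate, CC(C)OB(OC(C)C)OC(C)C; water, O
Why: Bromine–lithium exchange on 5 and 1,2-addition to the aldehyde give 8, a second exchange (faster than ortho-deprotonation at −78 °C) gives 9, and borylation with mild hydrolysis closes the boronic hemiester, which masks the carbinol and activates the ring for coupling; the racemic carbinol carbon becomes planar in step 6.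

**Step 4**
Reactants: 4 3-iodo-6-methoxy-2-(4-methoxyphenyl)-1-benzofuran-4-carbaldehyde; 10 the benzoxaborole
Product: 11 3-{2-[hydroxy(4-{[tri(propan-2-yl)silyl]oxy}phenyl)methyl]-3,5-dimethoxyphenyl}-6-methoxy-2-(4-methoxyphenyl)-1-benzofuran-4-carbaldehyde (racemic at the carbinol carbon)
Conditions: Pd(OAc)2 (5 mol%), 2-dicyclohexylphosphino-2',6'-dimethoxybiphenyl (SPhos, 10 mol%), K3PO4, THF/H2O 10:1, 50 °C
Reagents that add atoms: none
Why: Suzuki–Miyaura coupling, in which the iodide activated by the peri formyl group adds quickly to zerovalent palladium, the hydroxide-opened benzoxaborole transmetalates and the bulky electron-rich phosphine drives reductive elimination to the hindered biaryl, while the mild base at 50 °C spares the silyl ether and the aldehyde.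

**Step 5**
Reactants: 11 the biaryl carbinol
Product: 12 [2-(4-formyl-6-methoxy-2-(4-methoxyphenyl)-1-benzofuran-3-yl)-4,6-dimethoxyphenyl](4-{[tri(propan-2-yl)silyl]oxy}phenyl)methyl acetate (racemic)
Conditions: Ac2O, Et3N, 4-(dimethylamino)pyridine (cat.), CH2Cl2, 0 °C; neutral work-up, Et3N-deactivated silica
Reagents that add atoms: acetic anhydride, CC(=O)OC(C)=O
Why: DMAP-catalysed acylation of the secondary benzhydrol turns hydroxide into acetate, a leaving group whose release in step 6 produces only a weak base, and neither the aldehyde nor the aryl silyl ether reacts.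

**Step 6**
Reactants: 12 the benzhydryl acetate
Product: 15 (S)-tetra-O-methylhopeafuran, via caesium phenolate 13 (not isolated), via para-quinone methide 14 (not isolated)
Conditions: (5aR,10bS)-2-(pentafluorophenyl)-5a,10b-dihydro-4H,6H-indeno[2,1-b][1,2,4]triazolo[4,3-d][1,4]oxazin-2-ium tetrafluoroborate (20 mol%), CsF (1.1 equiv), 18-crown-6, 4 Å molecular sieves, THF, 0 °C → rt; AcOH quench at 0 °C
Reagents that add atoms: none
Why: Proposed new method: fluoride removes the silyl group, phenolate 13 expels acetate to give quinone methide 14, and the triazolylidene (freed by fluoride or acetate) converts the neighbouring aldehyde into a nucleophilic acyl anion equivalent that adds 1,6 to the methide carbon, two normally electrophilic carbons thus being joined in a seven-membered transition-state ring; the indane wall of the catalyst differentiates the two faces of the planar methide carbon and sets (S), biaryl and methide rotamers equilibrating faster than C–C bond formation, and the only base left is caesium acetate, too weak to enolise the product; the closest known reactions are the carbene-catalysed 1,6-addition of aldehydes to para-quinone methides giving α,α-diaryl ketones, the asymmetric intramolecular Stetter reaction with aminoindanol triazolium salts, and fluoride-triggered quinone methide generation under carbene catalysis.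

**Step 7**
Reactants: 15 (S)-tetra-O-methylhopeafuran
Product: 16 hopeafuran, (S)-enantiomer
Conditions: BBr3 (12 equiv), CH2Cl2, −78 → 0 °C; ice-water quench
Reagents that add atoms: none
Why: Lewis-acid ether cleavage, in which BBr3 coordinates each aryl methyl ether oxygen and bromide removes the methyl group by SN2, and the absence of base together with a temperature at or below 0 °C is intended to keep the benzylic α-stereocentre from enolising.

**Compound list**
1 | 2-bromo-3,5-dimethoxybenzaldehyde | O=Cc1cc(OC)cc(OC)c1Br | starting material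
2 | 1-ethynyl-4-methoxybenzene | C#Cc1ccc(OC)cc1 | starting material
3 | 3,5-dimethoxy-2-[(4-methoxyphenyl)ethynyl]benzaldehyde | COc1ccc(cc1)C#Cc1c(C=O)cc(OC)cc1OC | intermediate
4 | 3-iodo-6-methoxy-2-(4-methoxyphenyl)-1-benzofuran-4-carbaldehyde | O=Cc1cc(OC)cc2oc(-c3ccc(OC)cc3)c(I)c12 | intermediate
5 | (4-bromophenoxy)tri(propan-2-yl)silane | CC(C)[Si](Oc1ccc(Br)cc1)(C(C)C)C(C)C | starting material
6 | 2-bromo-4,6-dimethoxybenzaldehyde | O=Cc1c(Br)cc(OC)cc1OC | starting material
7 | {4-[tri(propan-2-yl)silyloxy]phenyl}lithium, formed in the flask in step 3 | [Li]c1ccc(O[Si](C(C)C)(C(C)C)C(C)C)cc1 | intermediate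
8 | lithium (2-bromo-4,6-dimethoxyphenyl){4-[tri(propan-2-yl)silyloxy]phenyl}methanolate, racemic, formed in the flask in step 3 | [Li]OC(c1ccc(O[Si](C(C)C)(C(C)C)C(C)C)cc1)c1c(Br)cc(OC)cc1OC | intermediate
9 | lithium (2-lithio-4,6-dimethoxyphenyl){4-[tri(propan-2-yl)silyloxy]phenyl}methanolate, racemic, formed in the flask in step 3 | [Li]OC(c1ccc(O[Si](C(C)C)(C(C)C)C(C)C)cc1)c1c([Li])cc(OC)cc1OC | intermediate
10 | 1-hydroxy-4,6-dimethoxy-3-{4-[tri(propan-2-yl)silyloxy]phenyl}-1,3-dihydro-2,1-benzoxaborole, racemic | OB1OC(c2ccc(O[Si](C(C)C)(C(C)C)C(C)C)cc2)c2c(OC)cc(OC)cc12 | intermediate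
11 | 3-{2-[hydroxy(4-{[tri(propan-2-yl)silyl]oxy}phenyl)methyl]-3,5-dimethoxyphenyl}-6-methoxy-2-(4-methoxyphenyl)-1-benzofuran-4-carbaldehyde, racemic at the carbinol carbon | O=Cc1cc(OC)cc2oc(-c3ccc(OC)cc3)c(c12)-c1cc(OC)cc(OC)c1C(O)c1ccc(O[Si](C(C)C)(C(C)C)C(C)C)cc1 | intermediate
12 | [2-(4-formyl-6-methoxy-2-(4-methoxyphenyl)-1-benzofuran-3-yl)-4,6-dimethoxyphenyl](4-{[tri(propan-2-yl)silyl]oxy}phenyl)methyl acetate, racemic | O=Cc1cc(OC)cc2oc(-c3ccc(OC)cc3)c(c12)-c1cc(OC)cc(OC)c1C(OC(C)=O)c1ccc(O[Si](C(C)C)(C(C)C)C(C)C)cc1 | intermediate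
13 | caesium 4-{acetoxy[2-(4-formyl-6-methoxy-2-(4-methoxyphenyl)-1-benzofuran-3-yl)-4,6-dimethoxyphenyl]methyl}phenolate, racemic, formed in the flask in step 6 | O=Cc1cc(OC)cc2oc(-c3ccc(OC)cc3)c(c12)-c1cc(OC)cc(OC)c1C(OC(C)=O)c1ccc([O-])cc1.[Cs+] | intermediate
14 | 3-{3,5-dimethoxy-2-[(4-oxocyclohexa-2,5-dien-1-ylidene)methyl]phenyl}-6-methoxy-2-(4-methoxyphenyl)-1-benzofuran-4-carbaldehyde (para-quinone methide), formed in the flask in step 6 | O=Cc1cc(OC)cc2oc(-c3ccc(OC)cc3)c(c12)-c1cc(OC)cc(OC)c1C=C1C=CC(=O)C=C1 | intermediate
15 | (S)-tetra-O-methylhopeafuran: hopeafuran with OMe at benzofuran C6, on the 2-aryl group and at both oxygens of the resorcinol ring; the 4-hydroxyphenyl group on the (S)-stereocentre is free | O=C1c2cc(OC)cc3oc(-c4ccc(OC)cc4)c(c23)-c2cc(OC)cc(OC)c2[C@@H]1c1ccc(O)cc1 | intermediate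
16 | hopeafuran, (S): 6-hydroxy-2-(4-hydroxyphenyl)benzofuran whose C3 carries a 3,5-dihydroxyphenyl ring and whose C4 carries a ketone carbon; the ketone carbon and ring carbon 2 of the dihydroxyphenyl ring are bridged by an (S)-CH bearing 4-hydroxyphenyl (seven-membered ring) | O=C1c2cc(O)cc3oc(-c4ccc(O)cc4)c(c23)-c2cc(O)cc(O)c2[C@@H]1c1ccc(O)cc1 | target

**Totals**
Total step count: 7. Longest linear sequence: 6 (steps 1, 2, 4, 5, 6, 7); step 3 is a one-step side branch.

**Three steps most likely to fail**

Step 6. Ring closure and enantiocontrol happen in one untested event: the aldehyde is hindered, the quinone methide is unshielded, and the sense and level of induction are unknown. The fallback sets out from 12 and separates ring closure from stereocontrol. The small achiral salt 2-(pentafluorophenyl)-6,7-dihydro-5H-pyrrolo[2,1-c][1,2,4]triazol-2-ium tetrafluoroborate with CsF/18-crown-6 closes the ring by the same acyl anion addition and gives racemic tetra-O-methylhopeafuran F1. Asymmetric transfer hydrogenation under dynamic kinetic resolution (RuCl(p-cymene)[(S,S)-TsDPEN], HCO2H/Et3N, DBU) follows; the ketone enantiomers interconvert through the enol while one is reduced, and the mirror-image complex is used if a test run shows the other sense. This gives the cis (S,S)-alcohol F2. Dess–Martin periodinane/NaHCO3 at 0 °C oxidises F2 back to the ketone without base, and the route is rejoined at 15.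

Step 7. BBr3 may enolise the Lewis-acid-complexed ketone and erode the ee. The fallback sets out from 15, stops protecting the stereocentre and sets it after deprotection. BBr3 at room temperature gives material of low or zero ee, racemic hopeafuran F3. TMSOTf/Et3N in CH2Cl2 silylates the five phenols and the ketone to the hexakis(trimethylsilyl) enol ether F4, which has no stereocentre. A BINOL-derived N-triflyl thiophosphoramide carrying 2,4,6-triisopropylphenyl groups at the 3 and 3' positions (10 mol%; the antipode that gives the drawn configuration of 16), with phenol as stoichiometric proton source in toluene, protonates the silyl enol ether enantioselectively. MeOH/citric acid work-up removes the aryl silyl ethers without base, and the route is rejoined at 16.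

Step 4. The biaryl has three ortho substituents, the benzoxaborole transmetalates slowly, and protodeboronation competes. The fallback reverses the polarity of the coupling. It sets out from 4: Miyaura borylation (B2pin2, Pd(dppf)Cl2, KOAc, dioxane, 80 °C) gives the pinacol boronate F5. In the flask of step 3, alkoxide 8 is quenched with aq NH4Cl instead of being lithiated again, which gives the bromo carbinol F6. Coupling of F5 with F6 (Pd(OAc)2, 2-dicyclohexylphosphino-2',4',6'-triisopropylbiphenyl, K3PO4, THF/H2O, 60 °C) rejoins the route at 11.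

**Further compounds**
F1 | step 6 | racemic tetra-O-methylhopeafuran | O=C1c2cc(OC)cc3oc(-c4ccc(OC)cc4)c(c23)-c2cc(OC)cc(OC)c2C1c1ccc(O)cc1
F2 | step 6 | cis alcohol from reduction of the ketone of 15, (S) at the carbinol carbon and (S) at the carbon bearing 4-hydroxyphenyl | O[C@@H]1c2cc(OC)cc3oc(-c4ccc(OC)cc4)c(c23)-c2cc(OC)cc(OC)c2[C@@H]1c1ccc(O)cc1
F3 | step 7 | racemic hopeafuran | O=C1c2cc(O)cc3oc(-c4ccc(O)cc4)c(c23)-c2cc(O)cc(O)c2C1c1ccc(O)cc1
F4 | step 7 | hexakis(trimethylsilyl) derivative of the enol form of hopeafuran (five aryl silyl ethers and the silyl enol ether of the ring ketone) | C[Si](C)(C)OC1=C(c2ccc(O[Si](C)(C)C)cc2)c2c(O[Si](C)(C)C)cc(O[Si](C)(C)C)cc2-c2c(-c3ccc(O[Si](C)(C)C)cc3)oc3cc(O[Si](C)(C)C)cc1c23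
F5 | step 4 | 6-methoxy-2-(4-methoxyphenyl)-3-(4,4,5,5-tetramethyl-1,3,2-dioxaborolan-2-yl)-1-benzofuran-4-carbaldehyde | O=Cc1cc(OC)cc2oc(-c3ccc(OC)cc3)c(B3OC(C)(C)C(C)(C)O3)c12
F6 | step 4 | (2-bromo-4,6-dimethoxyphenyl)(4-{[tri(propan-2-yl)silyl]oxy}phenyl)methanol, racemic | OC(c1ccc(O[Si](C(C)C)(C(C)C)C(C)C)cc1)c1c(Br)cc(OC)cc1OC
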